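**Retrosynthetic overview**
1. End game: the 2,3-dihydrofuran comes from dehydration of a C15 lactol; the 9α,13-ether and the 8β-oxygen come from opening (at C9, by the C13 hydroxyl) of an 8β,9β-epoxide placed by the 7β-hydroxyl; the side chain is joined at C9 by acetylide addition and carbonyl transposition on a ring B vinylogous ester.
2. Ring B: Dieckmann-type closure C7–C8 of an ethyl ketone onto a δ-lactone C19–O–C7, which also unmasks the C19 hydroxyl.
3. Ring A (key step): formal [3+3] union of a 2-methyl-1,3-diketone bis(silyl enol ether) (C2–C1–C10, carrying C9) with a lactone aldehyde (C3–C4–C5): aldol C2–C3, then Michael C5–C10; the C1 ketone is removed afterwards.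
4. Enabling feature: in ring A the quaternary C10 lies between C1 and the oxygenated C9, and 1,3 to the quaternary C4, whose 4β-CH2O (C19) is cis to C6. C10 can therefore be the central carbon of a 1,3-dicarbonyl bis-nucleophile, and C3/C5 a bis-electrophile held on a temporary C19–O–C7 lactone ring.
5. Ring order: temporary δ-lactone → ring A → ring B → tetrahydrofuran → dihydrofuran; absolute configuration comes from C4 (diol desymmetrisation) and C13 (Sharpless epoxidation).

Key step: step 8

Remark: atoms carry labdane numbers (C1–C20); α/β refer to the usual drawing with the C10 methyl β.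
Remark: the acetal carbon C15 is carried as a mixture of epimers (it becomes sp2 in step 24) and C8 is enolisable until step 16; these centres are left open in the SMILES.
Remark: in step 3 the ligand antipode that gives the R monoester is used; its sense of induction has to be established on the first run.

Step 1
Reactants: 1 diethyl ethylidenemalonate
Product: 2 diethyl 2-methyl-2-vinylmalonate
Conditions: LiN(iPr)2, THF–DMPU, −78 °C; MeI, −78 °C to rt
Reagents that add atoms: iodomethane, CI
Why: Deconjugative α-alkylation of an alkylidene malonate: γ-deprotonation gives the dienolate, which is methylated at the α-carbon to the quaternary centre (later C4) bearing the vinyl group (later C5); no stereocentre arises.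

Step 2
Reactants: 2 diethyl 2-methyl-2-vinylmalonate
Product: 3 2-methyl-2-vinylpropane-1,3-diol
Conditions: LiAlH4, THF, 0 °C to rt
Reagents that add atoms: none
Why: Exhaustive hydride reduction of both ester groups gives the prochiral 2,2-disubstituted propane-1,3-diol.

Step 3
Reactants: 3 2-methyl-2-vinylpropane-1,3-diol
Product: 4 (R)-2-(hydroxymethyl)-2-methylbut-3-en-1-yl acrylate
Conditions: CuCl2 (10 mol %), Ph-BOX ligand (antipode chosen for the R ester), acryloyl chloride, Et3N, THF, −78 °C
Reagents that add atoms: acryloyl chloride, C=CC(Cl)=O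
Why: Copper–bis(oxazoline)-catalysed desymmetrising mono-acylation of a 2,2-disubstituted propane-1,3-diol: the chiral copper-bound diol is acylated at one enantiotopic hydroxyl, which sets the quaternary stereocentre C4 (acrylate arm = C19, free arm = C3).

Step 4
Reactants: 4 (R)-2-(hydroxymethyl)-2-methylbut-3-en-1-yl acrylate
Product: 5 (R)-5-(hydroxymethyl)-5-methyl-5,6-dihydro-2H-pyran-2-one
Conditions: second-generation Grubbs catalyst (H2IMes)(PCy3)Cl2Ru=CHPh (5 mol %), CH2Cl2, 40 °C
Reagents that add atoms: none
Why: Ring-closing metathesis of the acrylate with the vinyl group gives the unsaturated δ-lactone, whose ring fixes the Z geometry of the future C5=C6 acceptor; C4 is not touched.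

Step 5
Reactants: 5 (R)-5-(hydroxymethyl)-5-methyl-5,6-dihydro-2H-pyran-2-one
Product: 6 (S)-3-methyl-6-oxo-3,6-dihydro-2H-pyran-3-carbaldehyde
Conditions: Dess–Martin periodinane, CH2Cl2, rt
Reagents that add atoms: none
Why: Dess–Martin oxidation of the primary neopentyl alcohol gives the non-enolisable aldehyde (future C3), so the stereocentre cannot epimerise.

Step 6
Reactants: 7 hexane-2,4-dione
Product: 8 3-methylhexane-2,4-dione
Conditions: K2CO3, MeI, acetone, reflux
Reagents that add atoms: iodomethane, CI
Why: C-alkylation of the 1,3-diketone at its doubly activated central carbon puts in the future C20 methyl.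

Step 7
Reactants: 8 3-methylhexane-2,4-dione
Product: 9 3-methyl-2,4-bis(trimethylsilyloxy)hexa-1,3-diene
Conditions: LiN(iPr)2 (2.2 equiv), THF, −78 °C; Me3SiCl, −78 °C to rt
Reagents that add atoms: chlorotrimethylsilane, C[Si](C)(C)Cl
Why: Formation of the 1,3-diketone dianion (second deprotonation at the less substituted terminal CH3) and O,O-bis-silylation give the 1,3-bis(silyloxy)diene, a masked 1,3-bis-nucleophile (terminal CH2 = C2, central carbon = C10).

Step 8
Reactants: 6 (S)-3-methyl-6-oxo-3,6-dihydro-2H-pyran-3-carbaldehyde; 9 3-methyl-2,4-bis(trimethylsilyloxy)hexa-1,3-diene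
Product: 12 ring A enone keto lactone, via titanium-bound aldol adduct 10 (not isolated), via cyclised hydroxy ketone 11 (not isolated)
Conditions: TiCl4 (2.2 equiv), CH2Cl2, −78 to 0 °C; aq. NaHCO3; crude product: MsCl, Et3N, CH2Cl2, 0 °C to rt
Reagents that add atoms: none
Why: Proposed new method: TiCl4 activates the aldehyde of 6 and the terminal CH2 of diene 9 adds to it (vinylogous Mukaiyama aldol, C2–C3), which leaves a titanium-chelated 2-methyl-1,3-diketonate whose central carbon then adds to the TiCl4-activated unsaturated lactone (Mukaiyama–Michael, C5–C10); mesylation and E1cB loss of the aldol oxygen then give the enone, so that both C3 epimers converge. The closest known reaction type is the TiCl4-mediated formal [3+3] cyclisation of 1,3-bis(silyl enol ethers) with 1,3-dielectrophiles, run here with an aldehyde/Michael-acceptor pair that cannot aromatise because C4 and C10 are quaternary. Ring A is closed by a 6-(enolendo)-exo-trig Michael addition, the lactone C5=C6 bond being exocyclic to the new ring. C5 is set by the tether: the nucleophile hangs on C3 and can reach C5 only on the lactone face that carries C3, which puts H5 on the side of the C4 methyl and makes ring A cis-fused to the lactone. C10 is set by the chelated U-shaped diketonate in a chair transition state, which keeps the propanoyl group (C9) equatorial, syn to the enolate oxygen and away from the lactone, and the methyl axial, syn to C19. The step needs aldehyde-before-lactone chemoselectivity and terminal-before-central regioselectivity of the diene, secured by the higher electrophilicity of the aldehyde and the usual terminal reactivity of such dienes; the titanium-bound aldolate also cannot transacylate the lactone, which would erase the facial control.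

Step 9
Reactants: 12 ring A enone keto lactone
Product: 13 C1 tosylhydrazone of 12
Conditions: TsNHNH2 (1.05 equiv), AcOH (cat.), EtOH, rt
Reagents that add atoms: 4-methylbenzenesulfonohydrazide, NNS(=O)(=O)c1ccc(C)cc1
Why: Tosylhydrazone formation at the conjugated ring ketone (C1), which is far more accessible than the acyclic ketone flanked by the quaternary C10 and an ethyl group; the lactone does not react.

Step 10
Reactants: 13 C1 tosylhydrazone of 12
Product: 14 1-ene keto lactone
Conditions: catecholborane, CHCl3, 0 °C; NaOAc·3H2O, reflux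
Reagents that add atoms: none
Why: Catecholborane reduction of the α,β-unsaturated tosylhydrazone, then sulfinate loss and 1,5-hydrogen shift of the allylic diazene (alkene-transposing reductive deoxygenation), removes the C1 oxygen and leaves a C1=C2 alkene; no stereocentre is involved.

Step 11
Reactants: 14 1-ene keto lactone
Product: 16 vinylogous methyl ester (7-methoxy-7-en-9-one), via trans-decalin-7,9-dione 15 (not isolated)
Conditions: KOt-Bu (2.2 equiv), THF, 0 °C to rt; AcOH; then TsOH (cat.), MeOH–benzene, reflux
Reagents that add atoms: methanol, CO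
Why: Dieckmann-type intramolecular Claisen condensation: the potassium enolate of the ethyl ketone (C8) attacks the lactone carbonyl (C7), closing ring B trans-fused (both ring B bonds are equatorial on ring A) and freeing the C19 hydroxyl; acid-catalysed enol etherification then occurs at the less hindered C7 carbonyl of the 2-methyl-1,3-dione.

Step 12
Reactants: 17 2-bromoprop-2-en-1-ol; 18 ethynyltrimethylsilane
Product: 19 2-methylene-4-(trimethylsilyl)but-3-yn-1-ol
Conditions: PdCl2(PPh3)2 (3 mol %), CuI (5 mol %), Et3N, THF, rt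
Reagents that add atoms: none
Why: Sonogashira coupling of the vinyl bromide with the terminal alkyne gives the 2-alkynyl allylic alcohol (C16, C13, C14, C12, C11).

Step 13
Reactants: 19 2-methylene-4-(trimethylsilyl)but-3-yn-1-ol
Product: 20 (S)-{2-[(trimethylsilyl)ethynyl]oxiran-2-yl}methanol
Conditions: Ti(OiPr)4, L-(+)-diethyl tartrate, t-BuOOH, 4 Å MS, CH2Cl2, −20 °C
Reagents that add atoms: tert-butyl hydroperoxide, CC(C)(C)OO
Why: Sharpless asymmetric epoxidation of the 2-substituted allylic alcohol; L-(+)-tartrate delivers oxygen to the face that gives the S epoxide and so sets C13.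

Step 14
Reactants: 20 (S)-{2-[(trimethylsilyl)ethynyl]oxiran-2-yl}methanol; 21 1,3-dithiane
Product: 22 (S)-2-(1,3-dithian-2-ylmethyl)-4-(trimethylsilyl)but-3-yne-1,2-diol
Conditions: 21, n-BuLi, THF, −30 °C; then 20, −30 to 0 °C; aq. NH4Cl
Reagents that add atoms: none
Why: Opening of the 2,2-disubstituted epoxide at its CH2 terminus by 2-lithio-1,3-dithiane (formyl anion equivalent, future C15); the C–O bond at C13 is not broken, so its configuration is kept (a Payne shift before opening leads to the same enantiomer).

Step 15
Reactants: 22 (S)-2-(1,3-dithian-2-ylmethyl)-4-(trimethylsilyl)but-3-yne-1,2-diol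
Product: 24 (3S)-3-ethynyl-5-methoxyoxolan-3-ol, via silylated alkynyl furanoside 23 (not isolated)
Conditions: PhI(OCOCF3)2, MeOH–MeCN, 0 °C; then K2CO3, MeOH, rt
Reagents that add atoms: methanol, CO
Why: Oxidative dithioacetal cleavage in methanol gives the aldehyde-level carbon, which closes with the primary hydroxyl to the cyclic methyl acetal (a protected lactol); K2CO3/MeOH then removes the alkynyl silane.

Step 16
Reactants: 16 vinylogous methyl ester (7-methoxy-7-en-9-one); 24 (3S)-3-ethynyl-5-methoxyoxolan-3-ol
Product: 26 9-alkynyl 1,8-dien-7-one, via C9 carbinol adduct 25 (not isolated)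
Conditions: 24, n-BuLi (2 equiv), THF, −78 °C; CeCl3; 16 pre-treated with LiN(SiMe3)2 (1 equiv); −78 to 0 °C; aq. NH4Cl; then PPTS, wet MeOH, rt
Reagents that add atoms: water, O
Why: Stork–Danheiser sequence: 1,2-addition of the slim cerium acetylide to the hindered C9 carbonyl of the vinylogous ester, then acid-induced ionisation and hydrolysis, transposes the carbonyl to C7 and places the side chain on C9 of the C8=C9 enone; the C9 carbinol centre is lost again.

Step 17
Reactants: 26 9-alkynyl 1,8-dien-7-one
Product: 27 19-hydroxy 8-en-7-one with saturated side chain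
Conditions: H2 (1 atm), Rh/Al2O3 (5 wt % Rh), EtOAc, rt
Reagents that add atoms: none
Why: Heterogeneous hydrogenation saturates the alkyne and the disubstituted ring A alkene, while the tetrasubstituted conjugated C8=C9 bond should survive; rhodium is chosen to avoid hydrogenolysis of the propargylic C13–O bond.

Step 18
Reactants: 27 19-hydroxy 8-en-7-one with saturated side chain
Product: 28 19-acetoxy 8-en-7-one
Conditions: Ac2O, pyridine, CH2Cl2, 0 °C
Reagents that add atoms: acetic anhydride, CC(=O)OC(C)=O
Why: Acetylation of the primary C19 hydroxyl; the tertiary C13 hydroxyl does not react under these conditions.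

Step 19
Reactants: 28 19-acetoxy 8-en-7-one
Product: 29 19-acetoxy 8-en-7β-ol
Conditions: NaBH4, CeCl3·7H2O, MeOH, −40 °C
Reagents that add atoms: none
Why: Luche 1,2-reduction of the enone; axial hydride delivery from the α face should give the equatorial 7β-alcohol.

Step 20
Reactants: 29 19-acetoxy 8-en-7β-ol
Product: 31 9α,13-epoxy-7β,8β-diol, via 8β,9β-epoxide 30 (not isolated)
Conditions: VO(acac)2 (5 mol %), t-BuOOH, CH2Cl2, 0 °C to rt; then PPTS (10 mol %), rt
Reagents that add atoms: tert-butyl hydroperoxide, CC(C)(C)OO
Why: Vanadium-catalysed epoxidation directed by the allylic 7β-hydroxyl gives the 8β,9β-epoxide, and acid-catalysed 5-exo opening by the C13 hydroxyl at C9 with inversion (trans-diaxial opening) gives the 9α,13-ether and the 8β-hydroxyl.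

Step 21
Reactants: 31 9α,13-epoxy-7β,8β-diol
Product: 32 8β-hydroxy-7-ketone
Conditions: Dess–Martin periodinane, CH2Cl2, rt
Reagents that add atoms: none
Why: Dess–Martin oxidation of the secondary 7-alcohol; the tertiary 8-hydroxyl is inert.

Step 22
Reactants: 32 8β-hydroxy-7-ketone
Product: 33 8β,19-diacetate with C15 methyl acetal
Conditions: Ac2O, DMAP, Et3N, CH2Cl2, 40 °C
Reagents that add atoms: acetic anhydride, CC(=O)OC(C)=O
Why: DMAP-promoted acetylation of the hindered tertiary 8β-hydroxyl next to the ketone.

Step 23
Reactants: 33 8β,19-diacetate with C15 methyl acetal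
Product: 34 C15 lactol
Conditions: AcOH–H2O–THF (3:1:1), 40 °C
Reagents that add atoms: water, O
Why: Mild acid hydrolysis of the cyclic methyl acetal to the lactol; the esters, the ketone and the saturated 9,13-ether are stable under these conditions.

Step 24
Reactants: 34 C15 lactol
Product: 35 CNP0351241.1
Conditions: MsCl, Et3N (excess), CH2Cl2, −30 °C to rt; NaHCO3 work-up
Reagents that add atoms: none
Why: Mesylation of the lactol and base-induced elimination (the only β-hydrogens are on C14) give the 2,3-dihydrofuran under non-acidic conditions, which the acid-labile spiro enol ether requires.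

**Compound list**
1 | diethyl ethylidenemalonate | CC=C(C(=O)OCC)C(=O)OCC | starting material
2 | diethyl 2-methyl-2-vinylmalonate | C=CC(C)(C(=O)OCC)C(=O)OCC | intermediate
3 | 2-methyl-2-vinylpropane-1,3-diol | C=CC(C)(CO)CO | intermediate
4 | (R)-2-(hydroxymethyl)-2-methylbut-3-en-1-yl acrylate | C=CC(=O)OC[C@@](C)(CO)C=C | intermediate
5 | (R)-5-(hydroxymethyl)-5-methyl-5,6-dihydro-2H-pyran-2-one | OC[C@]1(C)COC(=O)C=C1 | intermediate
6 | (S)-3-methyl-6-oxo-3,6-dihydro-2H-pyran-3-carbaldehyde | O=C[C@]1(C)COC(=O)C=C1 | intermediate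
7 | hexane-2,4-dione | CCC(=O)CC(C)=O | starting material
8 | 3-methylhexane-2,4-dione | CCC(=O)C(C)C(C)=O | intermediate
9 | 3-methyl-2,4-bis(trimethylsilyloxy)hexa-1,3-diene (enol ether geometry open) | C=C(O[Si](C)(C)C)C(C)=C(CC)O[Si](C)(C)C | intermediate
10 | titanium-bound aldol adduct, drawn as the free hydroxy diketone on the lactone (C3 epimers) | CCC(=O)C(C)C(=O)CC(O)[C@]1(C)COC(=O)C=C1 | intermediate
11 | cyclised hydroxy ketone: ring A 3-hydroxy-1-ketone cis-fused to the δ-lactone (C3 epimers; 4α-CH3, 5α-H, 10β-CH3) | CCC(=O)[C@@]1(C)C(=O)CC(O)[C@]2(C)COC(=O)C[C@H]12 | intermediate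
12 | ring A enone keto lactone: 1-oxo-2-ene; C10 with β-CH3 and propanoyl (C9, C8, C17); 5α-H; 4α-CH3; δ-lactone C4–C19H2–O–C7(=O)–C6H2–C5 cis-fused | CCC(=O)[C@@]1(C)C(=O)C=C[C@]2(C)COC(=O)C[C@H]12 | intermediate
13 | C1 tosylhydrazone of 12 | CCC(=O)[C@@]1(C)C(=NNS(=O)(=O)c3ccc(C)cc3)C=C[C@]2(C)COC(=O)C[C@H]12 | intermediate
14 | 1-ene keto lactone (C1 oxygen removed, C1=C2) | CCC(=O)[C@@]1(C)C=CC[C@]2(C)COC(=O)C[C@H]12 | intermediate
15 | trans-decalin-7,9-dione: 19-hydroxy, 4α-CH3, 8-CH3, 10β-CH3, 5α-H, 1-ene | OC[C@@]1(C)CC=C[C@]2(C)C(=O)C(C)C(=O)C[C@@H]12 | intermediate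
16 | vinylogous methyl ester: 19-hydroxy-7-methoxy-1,7-dien-9-one | OC[C@@]1(C)CC=C[C@]2(C)C(=O)C(C)=C(OC)C[C@@H]12 | intermediate
17 | 2-bromoprop-2-en-1-ol | OCC(Br)=C | starting material
18 | ethynyltrimethylsilane | C#C[Si](C)(C)C | starting material
19 | 2-methylene-4-(trimethylsilyl)but-3-yn-1-ol | OCC(=C)C#C[Si](C)(C)C | intermediate
20 | (S)-{2-[(trimethylsilyl)ethynyl]oxiran-2-yl}methanol | OC[C@@]1(C#C[Si](C)(C)C)CO1 | intermediate
21 | 1,3-dithiane | C1CSCSC1 | starting material
22 | (S)-2-(1,3-dithian-2-ylmethyl)-4-(trimethylsilyl)but-3-yne-1,2-diol | OC[C@@](O)(C#C[Si](C)(C)C)CC1SCCCS1 | intermediate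
23 | (3S)-5-methoxy-3-[(trimethylsilyl)ethynyl]oxolan-3-ol (C5 epimers) | COC1C[C@](O)(C#C[Si](C)(C)C)CO1 | intermediate
24 | (3S)-3-ethynyl-5-methoxyoxolan-3-ol (C5 epimers) | COC1C[C@](O)(C#C)CO1 | intermediate
25 | C9 carbinol adduct of the acetylide to 16 (C9 epimers) | OC[C@@]1(C)CC=C[C@]2(C)C(O)(C#C[C@@]3(O)CC(OC)OC3)C(C)=C(OC)C[C@@H]12 | intermediate
26 | 9-alkynyl 1,8-dien-7-one: 19-hydroxy; C9–C≡C–C13(OH) in the methyl furanoside | OC[C@@]1(C)CC=C[C@]2(C)C(C#C[C@@]3(O)CC(OC)OC3)=C(C)C(=O)C[C@@H]12 | intermediate
27 | 19-hydroxy 8-en-7-one with saturated C11–C12 chain and 13-hydroxy methyl furanoside | OC[C@@]1(C)CCC[C@]2(C)C(CC[C@@]3(O)CC(OC)OC3)=C(C)C(=O)C[C@@H]12 | intermediate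
28 | 19-acetoxy 8-en-7-one | CC(=O)OC[C@@]1(C)CCC[C@]2(C)C(CC[C@@]3(O)CC(OC)OC3)=C(C)C(=O)C[C@@H]12 | intermediate
29 | 19-acetoxy 8-en-7β-ol | CC(=O)OC[C@@]1(C)CCC[C@]2(C)C(CC[C@@]3(O)CC(OC)OC3)=C(C)[C@@H](O)C[C@@H]12 | intermediate
30 | 8β,9β-epoxide with 7β- and 13-hydroxyls | CC(=O)OC[C@@]1(C)CCC[C@@]2(C)[C@H]1C[C@H](O)[C@]3(C)O[C@]23CC[C@@]4(O)CC(OC)OC4 | intermediate
31 | 9α,13-epoxy-7β,8β-diol (19-acetate, C15 methyl acetal) | CC(=O)OC[C@@]1(C)CCC[C@@]2(C)[C@H]1C[C@H](O)[C@](C)(O)[C@]21CC[C@]2(CC(OC)OC2)O1 | intermediate
32 | 8β-hydroxy-7-ketone (19-acetate, C15 methyl acetal) | CC(=O)OC[C@@]1(C)CCC[C@@]2(C)[C@H]1CC(=O)[C@](C)(O)[C@]21CC[C@]2(CC(OC)OC2)O1 | intermediate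
33 | 8β,19-diacetate with C15 methyl acetal | CC(=O)OC[C@@]1(C)CCC[C@@]2(C)[C@H]1CC(=O)[C@](C)(OC(C)=O)[C@]21CC[C@]2(CC(OC)OC2)O1 | intermediate
34 | C15 lactol (8β,19-diacetate) | CC(=O)OC[C@@]1(C)CCC[C@@]2(C)[C@H]1CC(=O)[C@](C)(OC(C)=O)[C@]21CC[C@]2(CC(O)OC2)O1 | intermediate
35 | CNP0351241.1 (8β,19-diacetoxy-9α,13;15,16-diepoxylabd-14-en-7-one) | CC(=O)OC[C@@]1(C)CCC[C@@]2(C)[C@H]1CC(=O)[C@](C)(OC(C)=O)[C@]21CC[C@]2(C=COC2)O1 | target

**Totals and risks**
Total step count: 24. Longest linear sequence: 18 steps (steps 1–5, 8–11, 16–24).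

Step 8 (proposed new method). What may go wrong: the titanium-bound diketonate may fail to add to the hindered lactone β-carbon (C5, next to the quaternary C4), so the sequence stops at the aldol stage; facial control at C10 may also be poor. Fallback with known chemistry, setting out from 6 and 8: the lithium dianion of 8 (LiN(iPr)2, THF, −78 °C) would add to 6 to give the hydroxy diketone 10 as an isolated compound. Silylation (Et3SiCl, imidazole) would give the triethylsilyl ether of the aldol adduct F1. Cs2CO3 in MeCN would close ring A by intramolecular Michael addition to the silyloxy bicyclic keto lactone F2. DBU in toluene at 80 °C would then eliminate the silanol and rejoin the route at 12.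

Step 3. What may go wrong: poor discrimination between the enantiotopic hydroxyls (methyl versus vinyl on the quaternary carbon), or over-acylation to the diester. Fallback, setting out from 3: unselective mono-acryloylation (acryloyl chloride, Et3N, −40 °C) would give the racemic monoacrylate F3, and ring-closing metathesis the racemic hydroxymethyl lactone F4. Lipase-catalysed acetylation with vinyl acetate would then convert the S enantiomer into the (S)-acetoxymethyl lactone F5 and leave the R alcohol, so the route is rejoined at 5.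

Step 11. What may go wrong: C–C bond formation has to pass through a strained bridged tetrahedral intermediate, so lactone opening or base-induced retro-Michael epimerisation may outrun ring closure. Fallback, setting out from 14: methanolysis (K2CO3, MeOH) would give the hydroxy methyl ester F6, and silylation (t-BuMe2SiCl, imidazole) the silyl ether ester F7. An ordinary Dieckmann condensation (KOt-Bu, THF) would give the silyloxy decalindione F8. TsOH in MeOH would then form the enol ether with loss of the silyl group and rejoin the route at 16.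

Further compounds
F1 | step 8 | triethylsilyl ether of the aldol adduct 10 | CCC(=O)C(C)C(=O)CC(O[Si](CC)(CC)CC)[C@]1(C)COC(=O)C=C1
F2 | step 8 | silyloxy bicyclic keto lactone (triethylsilyl ether of 11) | CCC(=O)[C@@]1(C)C(=O)CC(O[Si](CC)(CC)CC)[C@]2(C)COC(=O)C[C@H]12
F3 | step 3 | racemic 2-(hydroxymethyl)-2-methylbut-3-en-1-yl acrylate | C=CC(=O)OCC(C)(CO)C=C
F4 | step 3 | racemic 5-(hydroxymethyl)-5-methyl-5,6-dihydro-2H-pyran-2-one | OCC1(C)COC(=O)C=C1
F5 | step 3 | (S)-(3-methyl-6-oxo-3,6-dihydro-2H-pyran-3-yl)methyl acetate | CC(=O)OC[C@@]1(C)COC(=O)C=C1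
F6 | step 11 | hydroxy methyl ester from methanolysis of 14 | CCC(=O)[C@@]1(C)C=CC[C@](C)(CO)[C@@H]1CC(=O)OC
F7 | step 11 | tert-butyldimethylsilyl ether of F6 | CCC(=O)[C@@]1(C)C=CC[C@](C)(CO[Si](C)(C)C(C)(C)C)[C@@H]1CC(=O)OC
F8 | step 11 | 19-silyloxy trans-decalin-7,9-dione | CC(C)(C)[Si](C)(C)OC[C@@]1(C)CC=C[C@]2(C)C(=O)C(C)C(=O)C[C@@H]12
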